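The α-methylene-γ-lactone (ring B: C11, C12, lactone O, C8, C7; germacranolide numbering) is cut at C7–C11 and O–C8. The exocyclic methylene carbon C13 lies 1,3 to the free C6 hydroxyl, so O6–C13 can serve as a tether: a (C6-oxymethyl)malonate places a malonyl radical at C11 next to a C7=C8 alkene. Mn(OAc)3/Cu(OAc)2 oxidation then closes a temporary tetrahydrofuran (ring A: O6, C13, C11, C7, C6) and ring B in one operation, setting C7 and C8 from C6. Ring A masks the 6-hydroxyl and the exo-methylene until a late retro-oxa-Michael opening; a Nozaki–Hiyama–Kishi reaction closes the ten-membered ring.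

Key step: step 7

Remark: atoms are numbered as in germacranolides (ring C1–C10 with C1 = enone CH, C2 = ketone, C4 = CH(CH3), C5 = ester carbinol, C6 = free carbinol, C7/C8 = lactone fusion, C10 = C(CH3); C11–C13 = lactone α-carbon, carbonyl, exo-methylene; C14, C15 = methyls); compounds 1, 6, 9 and 17 are taken as purchasable.

Step 1
Reactants: 1 propargyl alcohol
Product: 3 (Z)-3-iodo-2-methylprop-2-en-1-ol, via alkenylmagnesium alkoxide 2 (not isolated)
Conditions: MeMgBr (3 equiv), CuI (10 mol%), THF, −10 °C to rt; then I2, −78 to 0 °C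
Reagents that add atoms: methylmagnesium bromide C[Mg]Br; iodine II
Why: Copper-catalysed anti-carbomagnesiation of the propargylic alkoxide holds magnesium cis to the CH2O group in a five-membered chelate, so iodinolysis with retention should give the Z iodide that carries C1, C9, C10 and C14.

Step 2
Reactants: 3 (Z)-3-iodo-2-methylprop-2-en-1-ol
Product: 4 (Z)-3-bromo-1-iodo-2-methylprop-1-ene
Conditions: CBr4, PPh3, CH2Cl2, 0 °C
Reagents that add atoms: carbon tetrabromide BrC(Br)(Br)Br
Why: Appel bromination of the primary allylic alcohol proceeds by SN2 at the oxyphosphonium stage and leaves the vinyl iodide and its geometry untouched.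

Step 3
Reactants: 4 (Z)-3-bromo-1-iodo-2-methylprop-1-ene
Product: 5 (Z)-1-iodo-2-methylpenta-1,4-diene
Conditions: vinylmagnesium bromide, CuI (5 mol%), THF, −40 to 0 °C
Reagents that add atoms: vinylmagnesium bromide C=C[Mg]Br
Why: Copper-catalysed allyl–vinyl Grignard coupling should occur by direct substitution at the primary allylic bromide (the iodine-bearing terminus is blocked) much faster than any reaction of the vinyl iodide at this temperature.

Step 4
Reactants: 6 (R)-but-3-ene-1,2-diol
Product: 7 (2R)-1-[(tert-butyldiphenylsilyl)oxy]but-3-en-2-ol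
Conditions: TBDPSCl (1.05 equiv), imidazole, CH2Cl2, 0 °C
Reagents that add atoms: tert-butyl(chloro)diphenylsilane CC(C)(C)[Si](Cl)(c1ccccc1)c1ccccc1
Why: The bulky silyl chloride selects the primary hydroxyl (future C5); the C6 stereocentre is taken from the chiral pool.

Step 5
Reactants: 7 (2R)-1-[(tert-butyldiphenylsilyl)oxy]but-3-en-2-ol; 5 (Z)-1-iodo-2-methylpenta-1,4-diene (3 equiv)
Product: 8 (2R,3E,6Z)-1-[(tert-butyldiphenylsilyl)oxy]-7-iodo-6-methylhepta-3,6-dien-2-ol
Conditions: second-generation Hoveyda–Grubbs catalyst (5 mol%), CH2Cl2, 40 °C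
Reagents that add atoms: none
Why: Cross-metathesis of the terminal olefin of 5 with the allylic alcohol is driven by loss of ethylene and the trisubstituted iodoalkene is inert; the E isomer is expected but not essential, because C8 passes through a radical in step 7.

Step 6
Reactants: 8 (2R,3E,6Z)-1-[(tert-butyldiphenylsilyl)oxy]-7-iodo-6-methylhepta-3,6-dien-2-ol; 9 di-tert-butyl methylenemalonate
Product: 10 di-tert-butyl 2-({[(2R,3E,6Z)-1-[(tert-butyldiphenylsilyl)oxy]-7-iodo-6-methylhepta-3,6-dien-2-yl]oxy}methyl)propanedioate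
Conditions: KN(SiMe3)2 (1.0 equiv), THF, −78 °C; 9 (1.1 equiv); AcOH quench at −78 °C
Reagents that add atoms: none
Why: Oxa-Michael addition of the potassium alkoxide to the doubly activated methylene acceptor puts C13, C11 and C12 on O6; the hindered tert-butyl malonate anion should not add to a second acceptor, and silyl migration should be slow, before the cold quench.

Step 7
Reactants: 10 di-tert-butyl 2-({[(2R,3E,6Z)-1-[(tert-butyldiphenylsilyl)oxy]-7-iodo-6-methylhepta-3,6-dien-2-yl]oxy}methyl)propanedioate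
Product: 11 tert-butyl (3R,3aS,4R,6aR)-4-{[(tert-butyldiphenylsilyl)oxy]methyl}-3-[(2Z)-3-iodo-2-methylprop-2-en-1-yl]-1-oxotetrahydro-1H,3H-furo[3,4-c]furan-6a-carboxylate
Conditions: Mn(OAc)3·2H2O (2.2 equiv), Cu(OAc)2·H2O (1.0 equiv), degassed AcOH, 80 °C
Reagents that add atoms: none
Why: Mn(OAc)3 (trivalent manganese) oxidises the malonate through its manganese enolate to the electrophilic C11 malonyl radical, which adds 5-exo-trig to C7; Cu(OAc)2 (divalent copper) intercepts the C8 radical as an alkylcopper in the trivalent state, and the cis tert-butyl ester carbonyl oxygen displaces copper at C8 and sheds isobutylene, so C11–C7 and O–C8 form in one operation. The closest known reaction type is the oxidative free-radical cyclization of unsaturated malonates with Mn(OAc)3/Cu(OAc)2 that ends in lactonization by an ester carbonyl. Ring A closes by radical 5-exo-trig attack and ring B by a 5-exo-tet closure of oxygen on C8. C7 is set from C6 through a chair-like transition state with the CH2OTBDPS group pseudo-equatorial (6,7-trans on ring A); C8 is set in the lactonization, where the bicycle can only be cis-fused and the C9 chain takes the convex face (trans to C6 on ring B); C11 is quaternary and whichever of the two identical esters is cis to C8 closes. The step needs exo over endo closure, attack on C7=C8 and not on the iodoalkene, and lactonization in preference to β-hydride elimination; the 1,2-disubstituted alkene placed five atoms from the radical, the remoteness and lower electron density of the iodoalkene, and the proximity of an easily ionised tert-butyl ester should secure these.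

Step 8
Reactants: 11 tert-butyl (3R,3aS,4R,6aR)-4-{[(tert-butyldiphenylsilyl)oxy]methyl}-3-[(2Z)-3-iodo-2-methylprop-2-en-1-yl]-1-oxotetrahydro-1H,3H-furo[3,4-c]furan-6a-carboxylate
Product: 13 (3R,3aS,4R,6aS)-4-{[(tert-butyldiphenylsilyl)oxy]methyl}-3-[(2Z)-3-iodo-2-methylprop-2-en-1-yl]tetrahydro-1H,3H-furo[3,4-c]furan-1-one, via malonic half-acid 12 (not isolated)
Conditions: TFA/CH2Cl2 (1:4), 0 °C to rt; evaporate; toluene, 110 °C
Reagents that add atoms: none
Why: Acidolysis of the remaining tert-butyl ester and thermal decarboxylation of the lactone-activated acid through its enol should give the C11–H lactone, which can only protonate to the cis-fused bicycle.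

Step 9
Reactants: 13 (3R,3aS,4R,6aS)-4-{[(tert-butyldiphenylsilyl)oxy]methyl}-3-[(2Z)-3-iodo-2-methylprop-2-en-1-yl]tetrahydro-1H,3H-furo[3,4-c]furan-1-one
Product: 14 (3R,3aS,4R,6aS)-4-(hydroxymethyl)-3-[(2Z)-3-iodo-2-methylprop-2-en-1-yl]tetrahydro-1H,3H-furo[3,4-c]furan-1-one
Conditions: HF·pyridine, pyridine/THF, 0 °C to rt
Reagents that add atoms: none
Why: Fluoride-driven desilylation under buffered, non-basic conditions frees the C5 hydroxyl without opening the lactone or ring A.

Step 10
Reactants: 14 (3R,3aS,4R,6aS)-4-(hydroxymethyl)-3-[(2Z)-3-iodo-2-methylprop-2-en-1-yl]tetrahydro-1H,3H-furo[3,4-c]furan-1-one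
Product: 15 (3R,3aS,4R,6aS)-3-[(2Z)-3-iodo-2-methylprop-2-en-1-yl]-1-oxotetrahydro-1H,3H-furo[3,4-c]furan-4-carbaldehyde
Conditions: Dess–Martin periodinane, NaHCO3, CH2Cl2, 0 °C to rt
Reagents that add atoms: none
Why: Buffered Dess–Martin oxidation should give the α-alkoxy aldehyde without epimerising C6; it is used at once.

Step 11
Reactants: 15 (3R,3aS,4R,6aS)-3-[(2Z)-3-iodo-2-methylprop-2-en-1-yl]-1-oxotetrahydro-1H,3H-furo[3,4-c]furan-4-carbaldehyde
Product: 16 (3R,3aS,4R,6aS)-4-[(1R,2R)-1-hydroxy-2-methylbut-3-en-1-yl]-3-[(2Z)-3-iodo-2-methylprop-2-en-1-yl]tetrahydro-1H,3H-furo[3,4-c]furan-1-one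
Conditions: diisopropyl (S,S)-tartrate (E)-crotylboronate (1.5 equiv), 4 Å molecular sieves, toluene, −78 °C; aqueous work-up
Reagents that add atoms: diisopropyl (4S,5S)-2-[(2E)-but-2-en-1-yl]-1,3,2-dioxaborolane-4,5-dicarboxylate C/C=C/CB1O[C@H](C(=O)OC(C)C)[C@@H](C(=O)OC(C)C)O1
Why: Roush crotylboration: the E-crotyl group reacts through a closed chair transition state to give the 4,5-anti relationship, and the (S,S)-tartrate directs attack to the re face of the aldehyde, which sets C5 (R) and with it C4 (R) against the intrinsic facial bias of the aldehyde.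

Step 12
Reactants: 17 methyl angelate
Product: 18 (Z)-2-methylbut-2-en-1-ol
Conditions: iBu2AlH (2.2 equiv), CH2Cl2, −78 °C
Reagents that add atoms: none
Why: 1,2-Reduction of the conjugated ester by the aluminium hydride gives the allylic alcohol with the Z geometry retained.

Step 13
Reactants: 18 (Z)-2-methylbut-2-en-1-ol
Product: 19 (2S,3R)-(2,3-dimethyloxiran-2-yl)methanol
Conditions: Ti(OiPr)4 (10 mol%), L-(+)-diethyl tartrate (12 mol%), tert-butyl hydroperoxide, 4 Å molecular sieves, CH2Cl2, −20 °C
Reagents that add atoms: tert-butyl hydroperoxide CC(C)(C)OO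
Why: Sharpless asymmetric epoxidation: the L-(+)-tartrate titanium complex should deliver oxygen to the face that gives the (2S,3R)-epoxy alcohol, and the Z alkene fixes the two methyl groups trans on the oxirane.

Step 14
Reactants: 19 (2S,3R)-(2,3-dimethyloxiran-2-yl)methanol
Product: 20 (2R,3R)-2,3-dimethyloxirane-2-carboxylic acid
Conditions: RuCl3·xH2O (2 mol%), NaIO4 (3 equiv), MeCN/EtOAc/H2O, 0 °C to rt
Reagents that add atoms: sodium periodate [Na+].[O-]I(=O)(=O)=O; water O
Why: Catalytic RuO4 oxidation takes the primary alcohol to the acid through the aldehyde hydrate and leaves the oxirane intact; the C2 descriptor changes to R through priorities only.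

Step 15
Reactants: 16 (3R,3aS,4R,6aS)-4-[(1R,2R)-1-hydroxy-2-methylbut-3-en-1-yl]-3-[(2Z)-3-iodo-2-methylprop-2-en-1-yl]tetrahydro-1H,3H-furo[3,4-c]furan-1-one; 20 (2R,3R)-2,3-dimethyloxirane-2-carboxylic acid
Product: 22 C5 (2R,3R)-2,3-dimethyloxirane-2-carboxylate (epoxyangelate) of 16, via mixed anhydride 21 (not isolated)
Conditions: 20, 2,4,6-trichlorobenzoyl chloride, Et3N, THF, rt; then 16, DMAP, toluene, rt to 40 °C
Reagents that add atoms: none
Why: Yamaguchi esterification: the trichlorobenzoyl carbonyl of the mixed anhydride is blocked by its ortho chlorines, so DMAP transfers the epoxy-acyl group to the C5 hydroxyl, the only free one because O6 is locked in ring A.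

Step 16
Reactants: 22 C5 (2R,3R)-2,3-dimethyloxirane-2-carboxylate (epoxyangelate) of 16
Product: 24 C2 primary alcohol (22 with the vinyl group converted into CH2CH2OH), via B-alkyl-9-BBN adduct 23 (not isolated)
Conditions: 9-BBN (1.5 equiv), THF, 0 °C to rt; then 30% H2O2, aq. NaHCO3, 0 °C
Reagents that add atoms: hydrogen peroxide OO
Why: Anti-Markovnikov hydroboration–oxidation: 9-BBN selects the monosubstituted alkene over the trisubstituted iodoalkene and leaves esters alone, and mildly basic peroxide oxidises the C–B bond to the C2 alcohol.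

Step 17
Reactants: 24 C2 primary alcohol
Product: 25 C2 aldehyde (CH2CHO in place of CH2CH2OH)
Conditions: Dess–Martin periodinane, NaHCO3, CH2Cl2, 0 °C to rt
Reagents that add atoms: none
Why: Buffered Dess–Martin oxidation of the primary alcohol stops at the aldehyde and tolerates the lactone, the epoxy ester and the vinyl iodide.

Step 18
Reactants: 25 C2 aldehyde
Product: 26 macrocyclic allylic alcohol (ten-membered ring closed between C1 and C2; ring A intact; C2 epimers)
Conditions: CrCl2 (10 equiv), NiCl2 (2 mol%), DMSO/THF, rt, slow addition to 0.002 M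
Reagents that add atoms: none
Why: Nozaki–Hiyama–Kishi macrocyclization: zerovalent nickel inserts into the vinyl iodide with retention of the Z geometry, transmetalation gives a vinylchromium species (trivalent chromium) that adds to the aldehyde, and high dilution plus the rigid bicyclic core favour the ten-membered ring; both C2 epimers are carried on because C2 is oxidised in step 20.

Step 19
Reactants: 26 macrocyclic allylic alcohol
Product: 27 2-hydroxy analogue of vicolide D (C2 epimers; free 6-hydroxyl and exo-methylene lactone)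
Conditions: LiN(SiMe3)2 (2.5 equiv), THF, −78 to −30 °C; AcOH at −78 °C
Reagents that add atoms: none
Why: E1cB retro-oxa-Michael opening of ring A: the C11 lactone enolate expels the O6 alkoxide across C13–O6, driven by exchanging an ester enolate for an alkoxide and a conjugated exo-methylene lactone, while the cold acidic quench should prevent acyl shift from O5 and re-closure, which would be a disfavoured 5-endo-trig addition.

Step 20
Reactants: 27 2-hydroxy analogue of vicolide D
Product: 28 vicolide D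
Conditions: MnO2 (activated, 20 equiv), CH2Cl2, rt
Reagents that add atoms: none
Why: MnO2 oxidises only the allylic C2 alcohol to the Z enone and leaves the non-allylic C6 hydroxyl, the epoxide and the exo-methylene lactone untouched.

Compound list
1 | propargyl alcohol (prop-2-yn-1-ol) | C#CCO | starting material
2 | (Z)-alkenylmagnesium alkoxide BrMg–CH=C(CH3)–CH2–OMgBr (magnesium cis to CH2O) | Br[Mg]/C=C(C)\CO[Mg]Br | intermediate
3 | (Z)-3-iodo-2-methylprop-2-en-1-ol | OC/C(C)=C\I | intermediate
4 | (Z)-3-bromo-1-iodo-2-methylprop-1-ene | BrC/C(C)=C\I | intermediate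
5 | (Z)-1-iodo-2-methylpenta-1,4-diene | C=CC/C(C)=C\I | intermediate
6 | (R)-but-3-ene-1,2-diol | C=C[C@@H](O)CO | starting material
7 | (2R)-1-[(tert-butyldiphenylsilyl)oxy]but-3-en-2-ol | C=C[C@@H](O)CO[Si](c1ccccc1)(c1ccccc1)C(C)(C)C | intermediate
8 | (2R,3E,6Z)-1-[(tert-butyldiphenylsilyl)oxy]-7-iodo-6-methylhepta-3,6-dien-2-ol | I/C=C(C)\C/C=C/[C@@H](O)CO[Si](c1ccccc1)(c1ccccc1)C(C)(C)C | intermediate
9 | di-tert-butyl methylenemalonate (di-tert-butyl 2-methylidenepropanedioate) | C=C(C(=O)OC(C)(C)C)C(=O)OC(C)(C)C | starting material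
10 | di-tert-butyl 2-({[(2R,3E,6Z)-1-[(tert-butyldiphenylsilyl)oxy]-7-iodo-6-methylhepta-3,6-dien-2-yl]oxy}methyl)propanedioate | I/C=C(C)\C/C=C/[C@@H](OCC(C(=O)OC(C)(C)C)C(=O)OC(C)(C)C)CO[Si](c1ccccc1)(c1ccccc1)C(C)(C)C | intermediate
11 | tert-butyl (3R,3aS,4R,6aR)-4-{[(tert-butyldiphenylsilyl)oxy]methyl}-3-[(2Z)-3-iodo-2-methylprop-2-en-1-yl]-1-oxotetrahydro-1H,3H-furo[3,4-c]furan-6a-carboxylate (cis-fused rings A and B; both side chains on the convex face) | CC(C)(C)[Si](c1ccccc1)(c1ccccc1)OC[C@@H]2OC[C@@]3(C(=O)OC(C)(C)C)C(=O)O[C@H](C/C(C)=C\I)[C@@H]23 | intermediate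
12 | (3R,3aS,4R,6aS)-4-{[(tert-butyldiphenylsilyl)oxy]methyl}-3-[(2Z)-3-iodo-2-methylprop-2-en-1-yl]-1-oxotetrahydro-1H,3H-furo[3,4-c]furan-6a-carboxylic acid | CC(C)(C)[Si](c1ccccc1)(c1ccccc1)OC[C@@H]2OC[C@@]3(C(=O)O)C(=O)O[C@H](C/C(C)=C\I)[C@@H]23 | intermediate
13 | (3R,3aS,4R,6aS)-4-{[(tert-butyldiphenylsilyl)oxy]methyl}-3-[(2Z)-3-iodo-2-methylprop-2-en-1-yl]tetrahydro-1H,3H-furo[3,4-c]furan-1-one | CC(C)(C)[Si](c1ccccc1)(c1ccccc1)OC[C@@H]2OC[C@H]3C(=O)O[C@H](C/C(C)=C\I)[C@@H]23 | intermediate
14 | (3R,3aS,4R,6aS)-4-(hydroxymethyl)-3-[(2Z)-3-iodo-2-methylprop-2-en-1-yl]tetrahydro-1H,3H-furo[3,4-c]furan-1-one | OC[C@@H]1OC[C@H]2C(=O)O[C@H](C/C(C)=C\I)[C@@H]12 | intermediate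
15 | (3R,3aS,4R,6aS)-3-[(2Z)-3-iodo-2-methylprop-2-en-1-yl]-1-oxotetrahydro-1H,3H-furo[3,4-c]furan-4-carbaldehyde | O=C[C@@H]1OC[C@H]2C(=O)O[C@H](C/C(C)=C\I)[C@@H]12 | intermediate
16 | (3R,3aS,4R,6aS)-4-[(1R,2R)-1-hydroxy-2-methylbut-3-en-1-yl]-3-[(2Z)-3-iodo-2-methylprop-2-en-1-yl]tetrahydro-1H,3H-furo[3,4-c]furan-1-one | C=C[C@@H](C)[C@@H](O)[C@@H]1OC[C@H]2C(=O)O[C@H](C/C(C)=C\I)[C@@H]12 | intermediate
17 | methyl angelate (methyl (Z)-2-methylbut-2-enoate) | C/C=C(C)\C(=O)OC | starting material
18 | (Z)-2-methylbut-2-en-1-ol | C/C=C(C)\CO | intermediate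
19 | (2S,3R)-(2,3-dimethyloxiran-2-yl)methanol | C[C@H]1O[C@@]1(C)CO | intermediate
20 | (2R,3R)-2,3-dimethyloxirane-2-carboxylic acid | C[C@H]1O[C@@]1(C)C(=O)O | intermediate
21 | (2R,3R)-2,3-dimethyloxirane-2-carboxylic 2,4,6-trichlorobenzoic anhydride | C[C@H]1O[C@@]1(C)C(=O)OC(=O)c1c(Cl)cc(Cl)cc1Cl | intermediate
22 | C5 (2R,3R)-2,3-dimethyloxirane-2-carboxylate of 16: (1R,2R)-2-methyl-1-[bicyclic lactone-4-yl]but-3-en-1-yl ester | C=C[C@@H](C)[C@@H](OC(=O)[C@]3(C)O[C@@H]3C)[C@@H]1OC[C@H]2C(=O)O[C@H](C/C(C)=C\I)[C@@H]12 | intermediate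
23 | B-alkyl-9-borabicyclo[3.3.1]nonane adduct of 22 (boron on C2) | C1CCC2CCCC1B2CC[C@@H](C)[C@@H](OC(=O)[C@]3(C)O[C@@H]3C)[C@@H]4OC[C@H]5C(=O)O[C@H](C/C(C)=C\I)[C@@H]45 | intermediate
24 | C2 primary alcohol: (1R,2R)-4-hydroxy-2-methyl-1-[bicyclic lactone-4-yl]butyl (2R,3R)-2,3-dimethyloxirane-2-carboxylate | OCC[C@@H](C)[C@@H](OC(=O)[C@]3(C)O[C@@H]3C)[C@@H]1OC[C@H]2C(=O)O[C@H](C/C(C)=C\I)[C@@H]12 | intermediate
25 | C2 aldehyde: (1R,2R)-2-methyl-4-oxo-1-[bicyclic lactone-4-yl]butyl (2R,3R)-2,3-dimethyloxirane-2-carboxylate | O=CC[C@@H](C)[C@@H](OC(=O)[C@]3(C)O[C@@H]3C)[C@@H]1OC[C@H]2C(=O)O[C@H](C/C(C)=C\I)[C@@H]12 | intermediate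
26 | macrocyclic allylic alcohol: ten-membered ring with (Z)-C1=C10 and C2 carbinol (both epimers); O6 and C13 joined as ring A cis-fused to the 12,8-lactone; C5 epoxyangelate | C4[C@H]1C(=O)O[C@@H]2C/C(C)=C\C(O)C[C@@H](C)[C@@H](OC(=O)[C@]3(C)O[C@@H]3C)[C@H](O4)[C@@H]12 | intermediate
27 | 2-hydroxy analogue of vicolide D (C2 epimers; ketone replaced by CHOH) | C=C1C(=O)O[C@@H]2C/C(C)=C\C(O)C[C@@H](C)[C@@H](OC(=O)[C@]3(C)O[C@@H]3C)[C@H](O)[C@@H]12 | intermediate
28 | vicolide D | C=C1C(=O)O[C@@H]2C/C(C)=C\C(=O)C[C@@H](C)[C@@H](OC(=O)[C@]3(C)O[C@@H]3C)[C@H](O)[C@@H]12 | target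

Total step count: 20. Longest linear sequence: 16 steps (steps 1, 2, 3, 5 to 11 and 15 to 20).

Steps most likely to fail

Step 7. The C8 alkylcopper may lose a β-hydrogen toward C9 (diene formation) faster than the ester carbonyl captures it, or the radical closure may show poor 6,7-trans selectivity. The fallback makes the two bonds by two polar, stereospecific events. Setting out from 10, iodocarbocyclization (I2, Ti(OtBu)4, CuO, CH2Cl2, rt) would add the titanium malonate and iodine anti across the E alkene to give the iodide di-tert-butyl (4,5-trans)-5-{[(tert-butyldiphenylsilyl)oxy]methyl}-4-[(3Z)-1,4-diiodo-3-methylbut-3-en-1-yl]dihydrofuran-3,3(2H)-dicarboxylate F1. Heating F1 in toluene with 2,6-lutidine would let the cis ester carbonyl displace iodide with inversion at C8 and lose its tert-butyl group, which comes back to the route at 11.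

Step 19. Ring opening may be slow because the C13–O6 bond lies close to the plane of the C11 enolate, and the lithium alkoxide set free at O6 may attack the neighbouring C5 ester (acyl shift). The fallback is a silylative opening that never passes through a free alkoxide. Setting out from 26, TMSOTf and Et3N (CH2Cl2, −78 to 0 °C) would turn the lactone into its silyl ketene acetal and silylate O6 as an oxonium leaving group, giving after ring opening the 2,6-bis(trimethylsilyl) ether of the diol F2. Methanolysis of F2 with citric acid would come back to the route at 27.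

Step 11. Facial selectivity may be poor, because the tartrate reagent has to override the intrinsic bias of the α-alkoxy aldehyde (mismatched pair). The fallback is a Marshall propargylation, which also changes the way C2 is brought to the aldehyde level. Setting out from 15, the allenylzinc reagent generated from (S)-but-3-yn-2-yl methanesulfonate (Pd(OAc)2, PPh3, Et2Zn, THF, −20 °C; overall inversion at the propargylic carbon is assumed) would add through a closed transition state to give the anti homopropargylic alcohol (3R,3aS,4R,6aS)-4-[(1R,2R)-1-hydroxy-2-methylbut-3-yn-1-yl]-3-[(2Z)-3-iodo-2-methylprop-2-en-1-yl]tetrahydro-1H,3H-furo[3,4-c]furan-1-one F3. Yamaguchi esterification with 20 would give its C5 (2R,3R)-2,3-dimethyloxirane-2-carboxylate F4. Hydroboration of the terminal alkyne of F4 with dicyclohexylborane followed by buffered H2O2 would give the aldehyde directly and come back to the route at 25.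

Further compounds
F1 | step 7 | di-tert-butyl (4,5-trans)-5-{[(tert-butyldiphenylsilyl)oxy]methyl}-4-[(3Z)-1,4-diiodo-3-methylbut-3-en-1-yl]dihydrofuran-3,3(2H)-dicarboxylate | CC(C)(C)[Si](c1ccccc1)(c1ccccc1)OC[C@@H]1OCC(C(=O)OC(C)(C)C)(C(=O)OC(C)(C)C)[C@H]1[C@@H](I)C/C(C)=C\I
F2 | step 19 | 2,6-bis(trimethylsilyl) ether of diol 27 | C=C1C(=O)O[C@@H]2C/C(C)=C\C(O[Si](C)(C)C)C[C@@H](C)[C@@H](OC(=O)[C@]3(C)O[C@@H]3C)[C@H](O[Si](C)(C)C)[C@@H]12
F3 | step 11 | (3R,3aS,4R,6aS)-4-[(1R,2R)-1-hydroxy-2-methylbut-3-yn-1-yl]-3-[(2Z)-3-iodo-2-methylprop-2-en-1-yl]tetrahydro-1H,3H-furo[3,4-c]furan-1-one | C#C[C@@H](C)[C@@H](O)[C@@H]1OC[C@H]2C(=O)O[C@H](C/C(C)=C\I)[C@@H]12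
F4 | step 11 | C5 (2R,3R)-2,3-dimethyloxirane-2-carboxylate of F3 | C#C[C@@H](C)[C@@H](OC(=O)[C@]3(C)O[C@@H]3C)[C@@H]1OC[C@H]2C(=O)O[C@H](C/C(C)=C\I)[C@@H]12
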